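The 19-membered ring is not closed at a bridge C–C bond or at a diaryl ether. A linear tetra-aryl bis(benzyl bromide) is closed on sulfide as a 20-membered thiacyclophane, and the sulfur atom is then excised photochemically in trimethyl phosphite. This single-atom ring contraction (20 → 19) creates the CH2–CH2 bond between the benzylic carbons of catechol ring A and meta-phenylene ring D (ring B: para-phenylene; ring C: second catechol ring). It exploits the fact that both bridge carbons are benzylic, so the two C–S bonds are the weakest bonds in the ring. Rings A and C both come from 3-bromo-4,5-dimethoxybenzaldehyde.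

Key step: step 8

Assumption: the target SMILES has no stereocentre and no stereodescriptor, and no configurationally stable axis or plane is expected in this flexible 19-membered ring, so no enantiocontrol is required.

Step 1
Reactants: 1 3-bromo-4,5-dimethoxybenzaldehyde; 2 methyl 3-hydroxybenzoate
Product: 3 methyl 3-(5-formyl-2,3-dimethoxyphenoxy)benzoate
Conditions: CuI (10 mol %), N,N-dimethylglycine·HCl (30 mol %), Cs2CO3, 1,4-dioxane, 100 °C
Reagents that add atoms: none
Why: Ligand-accelerated Ullmann diaryl ether synthesis (ring C–O–ring D), in which the copper(I) aryloxide of 2 couples with the aryl bromide of 1, and aldehyde and ester are inert to Cs2CO3 in dry dioxane.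

Step 2
Reactants: 3 methyl 3-(5-formyl-2,3-dimethoxyphenoxy)benzoate; 4 [4-(benzyloxy)benzyl]triphenylphosphonium chloride
Product: 6 methyl 3-{5-[2-(4-benzyloxyphenyl)ethenyl]-2,3-dimethoxyphenoxy}benzoate (E/Z mixture), via phosphorus ylide 5 (not isolated)
Conditions: K2CO3, 18-crown-6 (cat.), CH2Cl2, reflux
Reagents that add atoms: none
Why: Wittig olefination of the non-enolisable aryl aldehyde by the semi-stabilised benzylic ylide 5 under solid–liquid phase-transfer conditions that spare the methyl ester; the alkene geometry is irrelevant because step 3 saturates it.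

Step 3
Reactants: 6 methyl 3-{5-[2-(4-benzyloxyphenyl)ethenyl]-2,3-dimethoxyphenoxy}benzoate
Product: 7 methyl 3-{5-[2-(4-hydroxyphenyl)ethyl]-2,3-dimethoxyphenoxy}benzoate
Conditions: H2 (1 atm), 10% Pd/C, EtOAc–MeOH, rt
Reagents that add atoms: none
Why: Heterogeneous catalytic hydrogenation should saturate the stilbene and hydrogenolyse the benzyl ether in one operation, while the diaryl ether, the aryl methyl ethers and the benzoate are stable.

Step 4
Reactants: 7 methyl 3-{5-[2-(4-hydroxyphenyl)ethyl]-2,3-dimethoxyphenoxy}benzoate; 1 3-bromo-4,5-dimethoxybenzaldehyde (second use)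
Product: 8 methyl 3-[5-(2-{4-[5-formyl-2,3-dimethoxyphenoxy]phenyl}ethyl)-2,3-dimethoxyphenoxy]benzoate
Conditions: CuI (10 mol %), N,N-dimethylglycine·HCl (30 mol %), Cs2CO3, 1,4-dioxane, 110 °C
Reagents that add atoms: none
Why: A second ligand-accelerated Ullmann ether coupling, now of the unhindered 4-alkylphenol 7 with 1, attaches ring A (ring A–O–ring B) with its formyl group as the future benzylic carbon.

Step 5
Reactants: 8 methyl 3-[5-(2-{4-[5-formyl-2,3-dimethoxyphenoxy]phenyl}ethyl)-2,3-dimethoxyphenoxy]benzoate
Product: 9 (3-{5-[2-(4-{5-(hydroxymethyl)-2,3-dimethoxyphenoxy}phenyl)ethyl]-2,3-dimethoxyphenoxy}phenyl)methanol (the diol)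
Conditions: LiAlH4, THF, 0 °C → rt; aq. NaOH work-up
Reagents that add atoms: none
Why: Hydride reduction with LiAlH4 should convert the aryl aldehyde (ring A) and the methyl benzoate (ring D) into the two benzylic alcohols in one step, with all ethers inert.

Step 6
Reactants: 9 the diol
Product: 10 1-(bromomethyl)-3-{5-[2-(4-{5-(bromomethyl)-2,3-dimethoxyphenoxy}phenyl)ethyl]-2,3-dimethoxyphenoxy}benzene (the bis(benzyl bromide))
Conditions: PBr3, CH2Cl2, 0 °C
Reagents that add atoms: phosphorus tribromide, BrP(Br)Br
Why: Primary benzylic alcohols are converted into bromides by SN2 displacement of their phosphite esters at 0 °C, conditions that do not cleave aryl methyl ethers.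

Step 7
Reactants: 10 the bis(benzyl bromide)
Product: 12 20-membered thiacyclophane (tetra-O-methyl target skeleton with ring A–CH2–S–CH2–ring D in place of the ethano bridge), via bromo thiolate 11 (not isolated)
Conditions: Na2S·9H2O (1.2 equiv), degassed DMF–THF, slow addition of 10 over 12 h (final 2 mM), rt
Reagents that add atoms: sodium sulfide (used as the nonahydrate), [Na+].[Na+].[S-2]
Why: Two consecutive SN2 displacements by sulfide under high dilution (thiacyclophane synthesis): the first, expected at the more electrophilic trioxygenated benzylic bromide, gives bromo thiolate 11, whose soft thiolate should close the 20-membered ring on the remaining benzylic bromide faster than it meets a second molecule.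

Step 8
Reactants: 12 20-membered thiacyclophane
Product: 13 tetra-O-methyl ether of the target (19-membered macrocycle)
Conditions: hν (254 nm, quartz), P(OMe)3 as solvent (3 mM), degassed, Ar, rt
Reagents that add atoms: none
Why: Excitation of the dibenzyl sulfide chromophore homolyses one benzylic C–S bond, P(OMe)3 captures the thiyl radical, and β-scission of the phosphoranyl radical releases (MeO)3P=S and the second benzyl radical, so that a tethered pair of benzyl radicals is left to recombine. The closest known reaction type is the photochemical sulfur extrusion from dibenzylic thiacyclophanes in trialkyl phosphites, the classical ring contraction to cyclophanes with ethano bridges. The 19-membered ring is closed by intramolecular radical–radical recombination of the two benzylic carbons (ring contraction 20 → 19), which remain linked through the 17 other ring atoms. No stereocentre is formed. The step needs cleavage of the C–S bonds in preference to the aryl C–O and O–CH3 bonds and recombination in preference to hydrogen abstraction or intermolecular coupling: the benzylic C–S bonds are the weakest in 12, the benzyl radicals have no β-hydrogen for disproportionation, and dilution keeps the coupling intramolecular.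

Step 9
Reactants: 13 tetra-O-methyl ether of the target
Product: 14 target CNP0511668.0
Conditions: BBr3 (8 equiv), CH2Cl2, −78 °C → rt; then H2O
Reagents that add atoms: none
Why: BBr3 coordinates each methoxy oxygen and bromide cleaves the O–CH3 bond by SN2, a standard exhaustive aryl methyl ether cleavage that leaves the diaryl ether bonds (no SN2 site) intact and frees the four phenols on aqueous work-up.

Compound list
1 | 3-bromo-4,5-dimethoxybenzaldehyde | O=Cc1cc(Br)c(OC)c(OC)c1 | starting material
2 | methyl 3-hydroxybenzoate | COC(=O)c1cccc(O)c1 | starting material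
3 | methyl 3-(5-formyl-2,3-dimethoxyphenoxy)benzoate | COC(=O)c1cccc(Oc2cc(C=O)cc(OC)c2OC)c1 | intermediate
4 | [4-(benzyloxy)benzyl]triphenylphosphonium chloride | [Cl-].C(c1ccc(OCc2ccccc2)cc1)[P+](c1ccccc1)(c1ccccc1)c1ccccc1 | starting material
5 | [4-(benzyloxy)benzylidene]triphenylphosphorane (ylide) | C(c1ccc(OCc2ccccc2)cc1)=P(c1ccccc1)(c1ccccc1)c1ccccc1 | intermediate (not isolated)
6 | methyl 3-{5-[2-(4-benzyloxyphenyl)ethenyl]-2,3-dimethoxyphenoxy}benzoate (E/Z mixture, geometry not specified) | COC(=O)c1cccc(Oc2cc(C=Cc3ccc(OCc4ccccc4)cc3)cc(OC)c2OC)c1 | intermediate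
7 | methyl 3-{5-[2-(4-hydroxyphenyl)ethyl]-2,3-dimethoxyphenoxy}benzoate | COC(=O)c1cccc(Oc2cc(CCc3ccc(O)cc3)cc(OC)c2OC)c1 | intermediate
8 | methyl 3-[5-(2-{4-[5-formyl-2,3-dimethoxyphenoxy]phenyl}ethyl)-2,3-dimethoxyphenoxy]benzoate | COC(=O)c1cccc(Oc2cc(CCc3ccc(Oc4cc(C=O)cc(OC)c4OC)cc3)cc(OC)c2OC)c1 | intermediate
9 | (3-{5-[2-(4-{5-(hydroxymethyl)-2,3-dimethoxyphenoxy}phenyl)ethyl]-2,3-dimethoxyphenoxy}phenyl)methanol | OCc1cccc(Oc2cc(CCc3ccc(Oc4cc(CO)cc(OC)c4OC)cc3)cc(OC)c2OC)c1 | intermediate
10 | 1-(bromomethyl)-3-{5-[2-(4-{5-(bromomethyl)-2,3-dimethoxyphenoxy}phenyl)ethyl]-2,3-dimethoxyphenoxy}benzene | BrCc1cccc(Oc2cc(CCc3ccc(Oc4cc(CBr)cc(OC)c4OC)cc3)cc(OC)c2OC)c1 | intermediate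
11 | sodium thiolate from displacement of the ring-A benzylic bromide of 10 (ring-D CH2Br intact) | [Na+].[S-]Cc1cc(Oc2ccc(CCc3cc(OC)c(OC)c(Oc4cccc(CBr)c4)c3)cc2)c(OC)c(OC)c1 | intermediate (not isolated)
12 | 20-membered thiacyclophane (ring A–CH2–S–CH2–ring D; four OMe) | COc1cc2cc(c1OC)Oc1ccc(cc1)CCc1cc(OC)c(OC)c(c1)Oc1cccc(c1)CSC2 | intermediate
13 | tetra-O-methyl ether of the target | COc1cc2cc(c1OC)Oc1ccc(cc1)CCc1cc(OC)c(OC)c(c1)Oc1cccc(c1)CC2 | intermediate
14 | CNP0511668.0 | Oc1cc2cc(c1O)Oc1ccc(cc1)CCc1cc(O)c(O)c(c1)Oc1cccc(c1)CC2 | target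

Total step count: 9. Longest linear sequence: 9 steps (1 and 2 to 14).

Steps most likely to fail

Step 8. The excited state or the radical pair may leak into unproductive channels: hydrogen abstraction to open-chain bis-tolyl products, intermolecular coupling, or secondary photolysis of the aryl ether chromophores on prolonged irradiation. The fallback replaces the photochemical radical extrusion by an ionic, base-mediated one. It sets out from 12: oxidation with mCPBA (2.2 equiv, CH2Cl2, 0 °C) should give the cyclic sulfone F1. A Ramberg–Bäcklund reaction (KOH on alumina, CBr2F2, t-BuOH–CH2Cl2, rt) then proceeds by α-halogenation, episulfone closure and loss of SO2 to the 19-membered macrocyclic stilbene F2 (E/Z mixture). Hydrogenation (H2, Pd/C, EtOAc) comes back to the route at 13.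

Step 7. Intermolecular S-alkylation may outrun ring closure and give oligomers, and the electron-rich ring-A benzylic bromide may be lost to solvolysis during the long addition. The fallback closes the ring through a reversible S–S bond and then contracts it. It sets out from 10: KSAc in DMF should give the bis(thioacetate) F3, and NaOMe in MeOH the dithiol F4. Oxidation with I2/Et3N at high dilution gives the 21-membered cyclic disulfide F5, where thiol–disulfide exchange can return oligomers to the monomeric ring. Desulfurisation of the disulfide with P(NEt2)3 in benzene excises one sulfur and comes back to the route at 12.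

Step 4. Oxidative addition at the electron-rich, ortho-methoxy-flanked aryl bromide may be slow, so that hydrodebromination of 1 and stalling of the copper catalyst compete. The fallback reverses the roles of the two rings. It sets out from 7: Tf2O and pyridine in CH2Cl2 should give the aryl triflate F6. F6 is coupled with commercial 3-hydroxy-4,5-dimethoxybenzaldehyde (O=Cc1cc(O)c(OC)c(OC)c1) under palladium catalysis (Pd(OAc)2, t-BuXPhos, K3PO4, toluene, 100 °C), which comes back to the route at 8.

Further compounds
F1 | step 8 | 20-membered cyclic sulfone (S,S-dioxide of 12) | COc1cc2cc(c1OC)Oc1ccc(cc1)CCc1cc(OC)c(OC)c(c1)Oc1cccc(c1)CS(=O)(=O)C2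
F2 | step 8 | 19-membered macrocyclic stilbene (E/Z mixture, geometry not specified) | COc1cc2cc(c1OC)Oc1ccc(cc1)CCc1cc(OC)c(OC)c(c1)Oc1cccc(c1)C=C2
F3 | step 7 | bis(thioacetate) of 10 | CC(=O)SCc1cccc(Oc2cc(CCc3ccc(Oc4cc(CSC(C)=O)cc(OC)c4OC)cc3)cc(OC)c2OC)c1
F4 | step 7 | dithiol | SCc1cccc(Oc2cc(CCc3ccc(Oc4cc(CS)cc(OC)c4OC)cc3)cc(OC)c2OC)c1
F5 | step 7 | 21-membered cyclic disulfide | COc1cc2cc(c1OC)Oc1ccc(cc1)CCc1cc(OC)c(OC)c(c1)Oc1cccc(c1)CSSC2
F6 | step 4 | aryl triflate of 7 | COC(=O)c1cccc(Oc2cc(CCc3ccc(OS(=O)(=O)C(F)(F)F)cc3)cc(OC)c2OC)c1
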